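## Structural features

The target 28 is a daucane-type sesquiterpenoid ester: a cyclopentane (C1–C5) fused across the C1–C5 bond to a cyclohept-8-en-10-one (C1, C5–C10), giving a trans-hydroazulene. C1 is a quaternary fusion carbon that carries a methyl group and the C10 carbonyl; C5 is the fusion CH, with its hydrogen on the face opposite to the C1 methyl. The stereocentres are contiguous around C5: C4 is a tertiary carbinol with an isopropyl group, its hydroxyl on the face opposite to H5 and 1,3-anti to the C6 oxygen, and C6 carries the 4-methoxybenzoate with H6 anti to H5. The remaining functionality is the enone C8(Me)=C9–C10(=O). Three points are fragile. The C6 ester is vinylogously β to the carbonyl through C7 and can be expelled by base. The tertiary C4 alcohol ionises under acid and is in a retro-aldol relationship to C6 whenever C6 is an aldehyde. C5 is epimerisable at every stage in which C4 or C6 is a carbonyl. The real difficulty is the crowded C1–C5–C4–C6 array, where two fully substituted carbons flank C5 and the quaternary centre must be set trans to its neighbour, together with telling apart the two oxygenated ring carbons C6 and C10. The key step exploits the fact that C7–C8–C9 with the C8 methyl is an isobutene unit spanning C6 and C10, and that C6 and C10 are one-carbon arms on the adjacent, trans-disposed carbons C5 and C1 of an otherwise complete cyclopentane.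

## Logic of the disconnections

28 to 26 (through 27): no skeletal bond is cut. The C10 carbonyl is traced back to a carbinol and the C8=C9 bond to its exocyclic isomer. An exocyclic methylene between two carbinol carbons is what a 2-methylenepropane-1,3-diyl unit leaves behind, and oxidation erases the C10 stereocentre, so its configuration need not be controlled. The forward step must oxidise only the secondary C10 hydroxyl, and the alkene shift must stop at 28 without expelling the C6 acyloxy group.

26 to 24 and 25: the ester C–O bond at O6 is cut. The aroyl group is the base-labile element and is best attached late; removing it takes eight carbons off the problem. The forward step must acylate O6 in preference to the neopentyl O10 and the tertiary O4.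

24 to 23: the O4–Si bond is cut. O4 has to be masked while C6 is an aldehyde, but a silyl ether on O4 crowds O6 and could migrate to it. Removing it before acylation also keeps fluoride away from the later enone ester. The group must survive a tin fluoride reagent and a boron Lewis acid at low temperature yet leave with fluoride, which points to triethylsilyl.

23 to 20 and 6 (key): C6–C7 and C9–C10 are cut. Both bonds are allylic to C8 and each ends at a carbinol carbon, which is the retron of two carbonyl allylations by one three-carbon unit. The cut opens the seven-membered ring, removes C7–C9 and the C8 methyl carbon, and leaves a cyclopentane that already holds C1, C4 and C5. The forward step must allylate the two formyl groups one after the other within one molecule and must form the C6 carbinol in the right configuration.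

20 to 18 to 17: the C10 formyl group comes from cleavage of a C=C bond and the C6 formyl group from an acetal. Two different masks keep both aldehydes out of the organometallic steps and allow C6 to be released only after O4 is silylated. The forward steps must hydrolyse the acetal without epimerising C5 or losing the silyl ether, and cleave the alkene in the presence of an aldehyde.

17 to 15 to 14: the O4–Si bond and the C4–isopropyl bond are cut. The isopropyl group is added to a ketone whose C5 substituent sends the reagent to the opposite face, which puts O4 cis to the C5–C6 bond. The demand is addition, not enolisation or hydride transfer, at a hindered, enolisable β-alkoxy ketone.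

14 to 13 to 12: at the alkenyl carbon C10, C–H is traced to C–I and then to C–Si. Silicon is needed earlier, both to make the alkenyl metal and as a bulky group that steers the C5 substituent, but it must be gone before the alkene is cleaved. The exchange is placed at the ketone stage under neutral conditions so that C5, which loses its thermodynamic bias once silicon is removed, is not epimerised.

12 to 11: the C5–C6 bond is cut. The enol ether stores the regiochemistry of the conjugate-addition enolate, and a one-carbon electrophile at the acetal oxidation level installs the C6 arm already protected. The forward step needs attack anti to the silylated alkenyl group on C1.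

11 to 7 and 8: the C1–C10 bond and the enol O–Si bond are cut. The quaternary stereocentre comes from a catalytic enantioselective conjugate addition of an alkenyl metal to the β-methyl enone, so both starting materials are achiral and commercial. The demand is catalyst control at a β,β-disubstituted cyclopentenone and trapping of the enolate on oxygen.

6 to 4 to 1: the C–I bond and the C–Si bond of the linchpin are cut. The three-carbon unit goes back to a commercial allylic alcohol by dianion silylation. The iodide must be made without acid, which would protodesilylate the allylsilane.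

## Other disconnections considered

Alternative 1: The cut is C4–C5, which opens the cyclopentane. In the forward direction an enantiopure triazolylidene carbene turns the aldehyde of the symmetrical triketone A1 into an acyl anion equivalent, which adds to one of the two enantiotopic ring carbonyls and gives the α-ketol A2.
- In its favour: A1 should be available by one Michael addition to a symmetrical dione. The catalyst is metal-free, and five-membered ketol formation is the most reliable ring size for this chemistry. C1 and C5 are set in one event without cryogenic organoaluminium chemistry. On cost and operational simplicity this is equal to or better than step 3 of the chosen plan, and the route up to its key step is shorter.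
- Against it here: the ring fusion of A2 is cis and C5 carries a hydroxyl where the target has hydrogen in a trans fusion. C4 is a ketone that still needs an isopropyl group next to a tertiary alcohol. C6–C9 are bare methylenes, so the C6 oxygen, the C8 methyl and the C8=C9 bond must all be introduced on the seven-membered ring afterwards.
- Comparison: in structure, A2 has the ring system but little of the functionality, whereas 23 has every ring carbon and both ring oxygens in place. In mechanism, the benzoin addition is reversible and catalyst-controlled, while the annulation is irreversible and substrate-controlled. In step economy, the alternative is much longer after the key step.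

Alternative 2: The cuts are C1–C10 and C5–C6 on the cyclopentanone, with the seven-membered ring left to a later C8–C9 aldol condensation. The forward step is the conjugate addition of 9 to 7 as in step 3, but enolate 10 is intercepted by the ketal aldehyde A3 to give the aldol A4.
- In its favour: three components meet in one flask and C1, C5 and C6 are set together. The silicon is used productively, since the vinylsilane can become the C10 methyl ketone, so no iododesilylation, reduction or alkene cleavage is needed. The closing condensation would deliver the C8(Me)=C9–C10(=O) enone directly. On convergence and step count before ring closure it is better than the chosen plan, and it shares the same enantio-determining step, so it is equal there.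
- Against it here: the C6 configuration rests on the facial selectivity of an aluminium enolate aldol. The β-hydroxy ketone A4 can revert by retro-aldol under the isopropyl addition. The seven-membered aldol closure must beat the five-membered closure from the C7 enolate onto C10 and the β-elimination of the C6 oxygen from the C8 ketone.
- Comparison: in structure, A4 and 20 are of similar complexity. In mechanism, the chosen plan closes the ring by an irreversible allylsilane addition with no competing enolisation, while the alternative relies on a reversible aldol with regiochemical options. In step economy, the alternative is equal or better if the condensation behaves, but carries more risk at the ring-forming step.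

Alternative 3: The cut is the transannular C1–C5 bond. In the forward direction the ten-membered epoxy enone A5 is deprotonated at C1 and the enolate opens the epoxide at C5 with inversion, giving the bicyclic hydroxy enone A6.
- In its favour: the quaternary centre, the ring fusion and both rings form in one step. The C4 hydroxyl is released unprotected with its configuration fixed by the epoxide. A6 already holds the full skeleton, the enone and the C6 oxygen, so only an exchange of silyl for aroyl remains. After the key step it is shorter than the chosen plan, and it has no C6 against C10 differentiation problem; on both points it is better.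
- Against it here: A5 has a (Z)-trisubstituted enone, a trisubstituted epoxide and defined stereocentres in a ten-membered ring, and making it would probably cost more steps than the whole chosen route. Enolisation must occur at C1 and not at C7 or the C8 methyl, where an extended enolate could expel the C6 oxygen. The opening must occur at C5 along a trajectory that depends on the macrocycle conformation, so the trans fusion is not assured.
- Comparison: in structure, this is the most direct final bond. In mechanism, both plans depend on substrate conformation, but here a quaternary carbon is made by displacement at a hindered epoxide, whereas the chosen plan makes it catalytically at the start. In step economy, the alternative is better after the key step and worse before it.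

Key step: step 11

Remark: daucane numbering (C1–C10) is used for all ring positions; the conjugate addition in step 3 uses the enantiomer of the carbene ligand that gives the 3S adduct.
Remark: the order in which the two formyl groups of 20 react does not change the constitution of 23; the more exposed C10 formyl group is assumed to react first.
Remark: the C10 carbinol configuration in 22–26 is drawn as expected from Felkin–Anh addition; it is removed in step 14, so either epimer serves.

## Route

Step 1
Reactants: 1 2-methylprop-2-en-1-ol
Product: 4 2-[(trimethylsilyl)methyl]prop-2-en-1-ol, via dilithio dianion 2 (not isolated), via bis(trimethylsilyl) derivative 3 (not isolated)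
Conditions: n-BuLi (2.3 equiv), TMEDA, Et2O/THF, 0 °C → rt; Me3SiCl, −78 °C → rt; then 1 M aq H2SO4, THF, rt
Reagents that add atoms: chlorotrimethylsilane, C[Si](C)(C)Cl
Why: Alkoxide-directed allylic lithiation gives the O,C-dianion, which is silylated at both sites; the labile O–Si bond is then hydrolysed selectively (dianion silylation, silyl ether hydrolysis).

Step 2
Reactants: 4 2-[(trimethylsilyl)methyl]prop-2-en-1-ol
Product: 6 [2-(iodomethyl)prop-2-en-1-yl]trimethylsilane, via allylic mesylate 5 (not isolated)
Conditions: MsCl, Et3N, CH2Cl2, −20 °C; then NaI, acetone, rt, dark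
Reagents that add atoms: sodium iodide, [Na+].[I-]
Why: Sulfonylation followed by Finkelstein displacement; the conditions are neutral to mildly basic, so the acid-sensitive allylsilane should survive, and the iodide is used at once.

Step 3
Reactants: 7 3-methylcyclopent-2-en-1-one; 8 ethynyltrimethylsilane
Product: 11 trimethyl({(3S)-3-methyl-3-[1-(trimethylsilyl)ethenyl]cyclopent-1-en-1-yl}oxy)silane, via alkenylalane 9 (not isolated), via aluminium enolate 10 (not isolated)
Conditions: 8, iBu2AlH, hexanes, 55 °C; then 7, Cu(OTf)2 (5 mol%), chiral silver carbene complex Ag2L2 (2.5 mol%; L = enantiopure N-aryl-N′-(2-sulfonatoaryl)-4,5-diphenylimidazolin-2-ylidene), THF, −78 → −30 °C; then Me3SiOTf, −78 → 0 °C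
Reagents that add atoms: trimethylsilyl trifluoromethanesulfonate, C[Si](C)(C)OS(=O)(=O)C(F)(F)F
Why: Hydroalumination places aluminium on the silicon-bearing carbon, and the copper–carbene catalyst transfers this alkenyl group to the β-carbon of the enone (enantioselective conjugate addition), setting the quaternary C1 under catalyst control. O-Silylation of the aluminium enolate stores the enolate regiochemistry for step 4.

Step 4
Reactants: 11 trimethyl({(3S)-3-methyl-3-[1-(trimethylsilyl)ethenyl]cyclopent-1-en-1-yl}oxy)silane
Product: 12 (2S,3S)-2-(dimethoxymethyl)-3-methyl-3-[1-(trimethylsilyl)ethenyl]cyclopentan-1-one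
Conditions: HC(OMe)3, Me3SiOTf (5 mol%), CH2Cl2, −78 °C; pyridine quench
Reagents that add atoms: trimethyl orthoformate, COC(OC)OC
Why: Mukaiyama-type addition of the enol silane to the dimethoxycarbenium ion forms C5–C6 at the acetal oxidation level. The electrophile enters anti to the bulky silylated alkenyl group on C1, and the same trans isomer is the thermodynamic one, so C5 should be set cleanly.

Step 5
Reactants: 12 (2S,3S)-2-(dimethoxymethyl)-3-methyl-3-[1-(trimethylsilyl)ethenyl]cyclopentan-1-one
Product: 13 (2S,3S)-2-(dimethoxymethyl)-3-(1-iodoethenyl)-3-methylcyclopentan-1-one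
Conditions: N-iodosuccinimide, MeCN/ClCH2CN (4:1), 0 °C → rt, dark
Reagents that add atoms: N-iodosuccinimide, O=C1CCC(=O)N1I
Why: Electrophilic ipso-iododesilylation of the vinylsilane through a β-silyl cation; the medium is neutral, so the acetal and the epimerisable C5 centre should be untouched.

Step 6
Reactants: 13 (2S,3S)-2-(dimethoxymethyl)-3-(1-iodoethenyl)-3-methylcyclopentan-1-one
Product: 14 (2S,3R)-2-(dimethoxymethyl)-3-ethenyl-3-methylcyclopentan-1-one
Conditions: Bu3SnH, AIBN (cat.), PhH, 80 °C
Reagents that add atoms: none
Why: Radical chain reduction of the alkenyl iodide to the plain vinyl group; no acid or base is present, which matters because C5 has lost its thermodynamic bias once silicon is gone.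

Step 7
Reactants: 14 (2S,3R)-2-(dimethoxymethyl)-3-ethenyl-3-methylcyclopentan-1-one
Product: 15 (1R,2R,3R)-2-(dimethoxymethyl)-3-ethenyl-3-methyl-1-(propan-2-yl)cyclopentan-1-ol
Conditions: iPrMgCl, CeCl3, THF, −78 → 0 °C; aq NH4Cl
Reagents that add atoms: isopropylmagnesium chloride, CC(C)[Mg]Cl
Why: Organocerium 1,2-addition, chosen because the weakly basic reagent suppresses enolisation and β-hydride reduction. The reagent attacks the ketone face anti to the adjacent C5 dimethoxymethyl group, so the new C4–O bond is cis to the C5–C6 bond.

Step 8
Reactants: 15 (1R,2R,3R)-2-(dimethoxymethyl)-3-ethenyl-3-methyl-1-(propan-2-yl)cyclopentan-1-ol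
Product: 17 {[(1R,2R,3R)-2-(dimethoxymethyl)-3-ethenyl-3-methyl-1-(propan-2-yl)cyclopentyl]oxy}triethylsilane, via potassium alkoxide 16 (not isolated)
Conditions: KN(SiMe3)2, THF, −78 °C; Et3SiCl, −78 → 0 °C
Reagents that add atoms: chlorotriethylsilane, CC[Si](Cl)(CC)CC
Why: Silylation of the hindered tertiary alcohol through its alkoxide; the acid-free conditions leave the dimethyl acetal alone, and no carbonyl is present that could trigger retro-aldol cleavage.

Step 9
Reactants: 17 {[(1R,2R,3R)-2-(dimethoxymethyl)-3-ethenyl-3-methyl-1-(propan-2-yl)cyclopentyl]oxy}triethylsilane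
Product: 18 (1R,2R,5R)-2-ethenyl-2-methyl-5-(propan-2-yl)-5-[(triethylsilyl)oxy]cyclopentane-1-carbaldehyde
Conditions: 10% aq (CO2H)2 on SiO2, CH2Cl2, rt
Reagents that add atoms: water, O
Why: Mild acetal hydrolysis on wet acidic silica, which a tertiary triethylsilyl ether should tolerate. It is done before the alkene cleavage because ozone can oxidise acetal C–H bonds.

Step 10
Reactants: 18 (1R,2R,5R)-2-ethenyl-2-methyl-5-(propan-2-yl)-5-[(triethylsilyl)oxy]cyclopentane-1-carbaldehyde
Product: 20 (1S,2R,3R)-1-methyl-3-(propan-2-yl)-3-[(triethylsilyl)oxy]cyclopentane-1,2-dicarbaldehyde, via secondary ozonide 19 (not isolated)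
Conditions: O3, CH2Cl2, −78 °C; PPh3, −78 °C → rt; used crude
Reagents that add atoms: ozone, [O-][O+]=O
Why: Ozonolysis of the monosubstituted alkene with reductive work-up (Criegee mechanism) releases the C10 formyl group under cold, neutral conditions, so the epimerisable, elimination-prone dialdehyde is not exposed to acid or base.

Step 11
Reactants: 20 (1S,2R,3R)-1-methyl-3-(propan-2-yl)-3-[(triethylsilyl)oxy]cyclopentane-1,2-dicarbaldehyde; 6 [2-(iodomethyl)prop-2-en-1-yl]trimethylsilane
Product: 23 (3R,3aS,4S,8S,8aS)-8a-methyl-6-methylidene-3-(propan-2-yl)-3-[(triethylsilyl)oxy]decahydroazulene-4,8-diol, via allyltin reagent 21 (not isolated), via tin alkoxide 22 (not isolated)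
Conditions: 6 (1.05 equiv), SnF2, THF, 0 °C → rt; then solvent to CH2Cl2, BF3·OEt2, −78 → −40 °C; aq NaHCO3
Reagents that add atoms: none
Why: Divalent tin (SnF2) inserts into the C–I bond of 6 to give the tetravalent allyltin 21, which adds in Barbier fashion through a six-membered cyclic transition state to the more exposed formyl group of 20, the one on C1 (C10), forming C9–C10 and leaving tin alkoxide 22 with the allylsilane intact. BF3·OEt2 then activates the remaining C6 formyl group, and the allylsilane attacks it through its methylene terminus with loss of Me3SiF (intramolecular Hosomi–Sakurai reaction, anti SE2′), forming C6–C7 and placing the double bond exocyclic at C8. The closest known reaction type is the tin-mediated (3+4) annulation of 1,4-dicarbonyl compounds with this same iodide–allylsilane reagent. The seven-membered ring is closed in the second event by a 7-exo-trig addition to the aldehyde, with the carbonyl oxygen staying outside the ring. C10 is set in the intermolecular step by Felkin–Anh attack anti to C5, the largest substituent on C1, and is expected to be 10S; it is erased in step 14 and needs no control. C6 is set in the ring closure: the tether from C1 fixes the attacked face, and the BF3-bound oxygen takes the outward, pseudo-equatorial position syn to C5–H because the inward position lies between the cis C1 methyl and the C4 triethylsilyloxy group, which gives 6S with H6 anti to H5. The step needs the two formyl groups to react one after the other and not with two molecules of 21; this is secured by the shielding of the C6 formyl group (two fully substituted neighbours, both substituents cis to it), by near-stoichiometric 6, and by the symmetry of the linchpin about C8, so that the opposite order of attack gives the same diol. The tertiary triethylsilyl ether blocks retro-aldol cleavage and β-elimination along C4–C5–C6 and should tolerate SnF2 and BF3·OEt2 at low temperature.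

Step 12
Reactants: 23 (3R,3aS,4S,8S,8aS)-8a-methyl-6-methylidene-3-(propan-2-yl)-3-[(triethylsilyl)oxy]decahydroazulene-4,8-diol
Product: 24 (3R,3aS,4S,8S,8aS)-8a-methyl-6-methylidene-3-(propan-2-yl)decahydroazulene-3,4,8-triol
Conditions: Bu4NF, THF, 0 °C → rt
Reagents that add atoms: none
Why: Fluoride cleavage of the silyl ether, placed here because the triol has no base-sensitive group. It also frees the neighbourhood of O6 and removes the risk of silyl migration from O4 to O6 before acylation.

Step 13
Reactants: 24 (3R,3aS,4S,8S,8aS)-8a-methyl-6-methylidene-3-(propan-2-yl)decahydroazulene-3,4,8-triol; 25 4-methoxybenzoyl chloride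
Product: 26 (3R,3aS,4S,8S,8aS)-3,8-dihydroxy-8a-methyl-6-methylidene-3-(propan-2-yl)decahydroazulen-4-yl 4-methoxybenzoate
Conditions: 25 (1.1 equiv), pyridine, DMAP (cat.), CH2Cl2, −20 → 0 °C
Reagents that add atoms: none
Why: Nucleophile-catalysed acylation with a moderately reactive aroyl chloride. O6 is an equatorial secondary hydroxyl between a CH and a CH2, O10 is neopentyl (next to the quaternary C1) and O4 is tertiary, so O6 should react first.

Step 14
Reactants: 26 (3R,3aS,4S,8S,8aS)-3,8-dihydroxy-8a-methyl-6-methylidene-3-(propan-2-yl)decahydroazulen-4-yl 4-methoxybenzoate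
Product: 28 (3R,3aS,4S,8aS)-3-hydroxy-6,8a-dimethyl-8-oxo-3-(propan-2-yl)-1,2,3,3a,4,5,8,8a-octahydroazulen-4-yl 4-methoxybenzoate, via unconjugated enone 27 (not isolated)
Conditions: Dess–Martin periodinane, NaHCO3, CH2Cl2, 0 °C → rt; then DBU (0.2 equiv), rt
Reagents that add atoms: none
Why: Dess–Martin oxidation converts the only remaining secondary alcohol into the C10 ketone and leaves the tertiary C4 hydroxyl alone. Catalytic DBU then moves the exocyclic double bond into conjugation through the C9 dienolate, which is far more acidic than the C7 position from which the C6 ester could be eliminated.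

## Compound list

1 | 2-methylprop-2-en-1-ol | CC(=C)CO | starting material
2 | lithium 2-(lithiomethyl)prop-2-en-1-olate (dilithio dianion) | [Li]CC(=C)CO[Li] | intermediate
3 | trimethyl({2-[(trimethylsilyl)methyl]prop-2-en-1-yl}oxy)silane | C=C(CO[Si](C)(C)C)C[Si](C)(C)C | intermediate
4 | 2-[(trimethylsilyl)methyl]prop-2-en-1-ol | C=C(CO)C[Si](C)(C)C | intermediate
5 | 2-[(trimethylsilyl)methyl]prop-2-en-1-yl methanesulfonate | C=C(COS(C)(=O)=O)C[Si](C)(C)C | intermediate
6 | [2-(iodomethyl)prop-2-en-1-yl]trimethylsilane | C=C(CI)C[Si](C)(C)C | intermediate
7 | 3-methylcyclopent-2-en-1-one | CC1=CC(=O)CC1 | starting material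
8 | ethynyltrimethylsilane | C#C[Si](C)(C)C | starting material
9 | bis(2-methylpropyl)[1-(trimethylsilyl)ethenyl]alumane | C=C([Si](C)(C)C)[Al](CC(C)C)CC(C)C | intermediate
10 | bis(2-methylpropyl)aluminium (3S)-3-methyl-3-[1-(trimethylsilyl)ethenyl]cyclopent-1-en-1-olate | C=C([Si](C)(C)C)[C@@]1(C)CCC(O[Al](CC(C)C)CC(C)C)=C1 | intermediate
11 | trimethyl({(3S)-3-methyl-3-[1-(trimethylsilyl)ethenyl]cyclopent-1-en-1-yl}oxy)silane | C=C([Si](C)(C)C)[C@@]1(C)CCC(O[Si](C)(C)C)=C1 | intermediate
12 | (2S,3S)-2-(dimethoxymethyl)-3-methyl-3-[1-(trimethylsilyl)ethenyl]cyclopentan-1-one | COC(OC)[C@H]1C(=O)CC[C@]1(C)C(=C)[Si](C)(C)C | intermediate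
13 | (2S,3S)-2-(dimethoxymethyl)-3-(1-iodoethenyl)-3-methylcyclopentan-1-one | COC(OC)[C@H]1C(=O)CC[C@]1(C)C(I)=C | intermediate
14 | (2S,3R)-2-(dimethoxymethyl)-3-ethenyl-3-methylcyclopentan-1-one | COC(OC)[C@H]1C(=O)CC[C@]1(C)C=C | intermediate
15 | (1R,2R,3R)-2-(dimethoxymethyl)-3-ethenyl-3-methyl-1-(propan-2-yl)cyclopentan-1-ol | COC(OC)[C@H]1[C@](O)(C(C)C)CC[C@]1(C)C=C | intermediate
16 | potassium (1R,2R,3R)-2-(dimethoxymethyl)-3-ethenyl-3-methyl-1-(propan-2-yl)cyclopentan-1-olate | COC(OC)[C@H]1[C@]([O-])(C(C)C)CC[C@]1(C)C=C.[K+] | intermediate
17 | {[(1R,2R,3R)-2-(dimethoxymethyl)-3-ethenyl-3-methyl-1-(propan-2-yl)cyclopentyl]oxy}triethylsilane | COC(OC)[C@H]1[C@](O[Si](CC)(CC)CC)(C(C)C)CC[C@]1(C)C=C | intermediate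
18 | (1R,2R,5R)-2-ethenyl-2-methyl-5-(propan-2-yl)-5-[(triethylsilyl)oxy]cyclopentane-1-carbaldehyde | O=C[C@H]1[C@](O[Si](CC)(CC)CC)(C(C)C)CC[C@]1(C)C=C | intermediate
19 | (1R,2S,5R)-2-methyl-5-(propan-2-yl)-5-[(triethylsilyl)oxy]-2-(1,2,4-trioxolan-3-yl)cyclopentane-1-carbaldehyde (trioxolane carbon unassigned) | O=C[C@H]1[C@](O[Si](CC)(CC)CC)(C(C)C)CC[C@]1(C)C2OCOO2 | intermediate
20 | (1S,2R,3R)-1-methyl-3-(propan-2-yl)-3-[(triethylsilyl)oxy]cyclopentane-1,2-dicarbaldehyde | O=C[C@@H]1[C@@](C)(C=O)CC[C@@]1(O[Si](CC)(CC)CC)C(C)C | intermediate
21 | difluoro(iodo){2-[(trimethylsilyl)methyl]prop-2-en-1-yl}stannane | C=C(C[Sn](F)(F)I)C[Si](C)(C)C | intermediate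
22 | O-difluoro(iodo)stannyl derivative of (1R,2S,5R)-2-{(1S)-1-hydroxy-3-[(trimethylsilyl)methyl]but-3-en-1-yl}-2-methyl-5-(propan-2-yl)-5-[(triethylsilyl)oxy]cyclopentane-1-carbaldehyde | O=C[C@@H]1[C@@](C)([C@@H](O[Sn](F)(F)I)CC(=C)C[Si](C)(C)C)CC[C@@]1(O[Si](CC)(CC)CC)C(C)C | intermediate
23 | (3R,3aS,4S,8S,8aS)-8a-methyl-6-methylidene-3-(propan-2-yl)-3-[(triethylsilyl)oxy]decahydroazulene-4,8-diol | O[C@H]1CC(=C)C[C@H](O)[C@@]2(C)CC[C@@](O[Si](CC)(CC)CC)(C(C)C)[C@H]12 | intermediate
24 | (3R,3aS,4S,8S,8aS)-8a-methyl-6-methylidene-3-(propan-2-yl)decahydroazulene-3,4,8-triol | O[C@H]1CC(=C)C[C@H](O)[C@@]2(C)CC[C@@](O)(C(C)C)[C@H]12 | intermediate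
25 | 4-methoxybenzoyl chloride | COc1ccc(C(Cl)=O)cc1 | starting material
26 | (3R,3aS,4S,8S,8aS)-3,8-dihydroxy-8a-methyl-6-methylidene-3-(propan-2-yl)decahydroazulen-4-yl 4-methoxybenzoate | COc1ccc(C(=O)O[C@H]2CC(=C)C[C@H](O)[C@@]3(C)CC[C@@](O)(C(C)C)[C@H]23)cc1 | intermediate
27 | (3R,3aS,4S,8aS)-3-hydroxy-8a-methyl-6-methylidene-8-oxo-3-(propan-2-yl)decahydroazulen-4-yl 4-methoxybenzoate | COc1ccc(C(=O)O[C@H]2CC(=C)CC(=O)[C@@]3(C)CC[C@@](O)(C(C)C)[C@H]23)cc1 | intermediate
28 | (3R,3aS,4S,8aS)-3-hydroxy-6,8a-dimethyl-8-oxo-3-(propan-2-yl)-1,2,3,3a,4,5,8,8a-octahydroazulen-4-yl 4-methoxybenzoate | COc1ccc(C(=O)O[C@H]2CC(C)=CC(=O)[C@@]3(C)CC[C@@](O)(C(C)C)[C@H]23)cc1 | target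

## Step count and least certain steps

Total: 14 steps. Longest linear sequence: 12 steps (steps 3–14, from 7); steps 1 and 2 are a two-step branch that supplies 6.

Step 11 (key step). The most likely failure is closure through the other carbonyl rotamer, which would erode the diastereocontrol at C6. Also possible are a second intermolecular allylation of the hindered formyl group or protodesilylation of the allylsilane before ring closure. The fallback uses the wrong epimer instead of avoiding it. Setting out from 20 and 6, the annulation would then deliver the C6-epimeric diol (3R,3aS,4R,8S,8aS)-8a-methyl-6-methylidene-3-(propan-2-yl)-3-[(triethylsilyl)oxy]decahydroazulene-4,8-diol F1. Bu4NF would give the C6-epimeric triol F2. Mitsunobu esterification of F2 with 4-methoxybenzoic acid, PPh3 and diisopropyl azodicarboxylate should install the ester at C6 with inversion; the neopentyl O10 and the tertiary O4 are not expected to react. This gives 26, where the route is rejoined.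

Step 3. The weak point is incomplete O-silylation of the hindered aluminium enolate, so that part of the material is protonated on work-up and the enolate regiochemistry is lost. Competing transfer of an isobutyl group or insufficient enantioselectivity would also show up here. Fallback: setting out from 7 and 8, the conjugate addition is run as before, but enolate 10 is quenched with acetic anhydride to give the isolable enol acetate (3S)-3-methyl-3-[1-(trimethylsilyl)ethenyl]cyclopent-1-en-1-yl acetate F3. MeLi (2 equiv, THF, 0 °C) then releases the regiodefined lithium enolate, and Me3SiCl converts it into 11, where the route is rejoined.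

Step 7. Enolisation of the hindered ketone or β-hydride transfer from the isopropyl reagent may outrun addition, and the facial preference may be lower than expected. Fallback: setting out from 12, the carbon is introduced as an sp2 nucleophile that cannot deliver hydride. CH2=C(Me)MgBr with CeCl3 should give the isopropenyl carbinol (1S,2R,3S)-2-(dimethoxymethyl)-3-methyl-1-(prop-1-en-2-yl)-3-[1-(trimethylsilyl)ethenyl]cyclopentan-1-ol F4. Hydroxyl-directed hydrogenation with [Ir(cod)(PCy3)(py)]PF6 and H2 should reduce only the allylic-alcohol alkene and leave the hindered vinylsilane, giving the isopropyl carbinol F5. N-Iodosuccinimide converts F5 into the alkenyl iodide F6, and t-BuLi followed by MeOH replaces iodine by hydrogen to give 15, where the route is rejoined.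

Step 13. Discrimination between O6 and O10 may be insufficient, leading to acylation at O10 or at both positions. Fallback: setting out from 24, O4 and O6 are tied together with phenylboronic acid (toluene, MgSO4) as the cyclic phenylboronate F7, which leaves O10 as the only free hydroxyl. Dess–Martin oxidation gives the keto boronate F8. Exchange with pinacol releases the keto diol (3R,3aS,4S,8aS)-3,4-dihydroxy-8a-methyl-6-methylidene-3-(propan-2-yl)octahydroazulen-8(1H)-one F9. Its single secondary hydroxyl is acylated with 25 (pyridine, DMAP) to give 27, where the route is rejoined before the DBU treatment of step 14.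

## Further compounds

F1 | step 11 | (3R,3aS,4R,8S,8aS)-8a-methyl-6-methylidene-3-(propan-2-yl)-3-[(triethylsilyl)oxy]decahydroazulene-4,8-diol | O[C@@H]1CC(=C)C[C@H](O)[C@@]2(C)CC[C@@](O[Si](CC)(CC)CC)(C(C)C)[C@H]12
F2 | step 11 | (3R,3aS,4R,8S,8aS)-8a-methyl-6-methylidene-3-(propan-2-yl)decahydroazulene-3,4,8-triol | O[C@@H]1CC(=C)C[C@H](O)[C@@]2(C)CC[C@@](O)(C(C)C)[C@H]12
F3 | step 3 | (3S)-3-methyl-3-[1-(trimethylsilyl)ethenyl]cyclopent-1-en-1-yl acetate | C=C([Si](C)(C)C)[C@@]1(C)CCC(OC(C)=O)=C1
F4 | step 7 | (1S,2R,3S)-2-(dimethoxymethyl)-3-methyl-1-(prop-1-en-2-yl)-3-[1-(trimethylsilyl)ethenyl]cyclopentan-1-ol | COC(OC)[C@H]1[C@](O)(C(C)=C)CC[C@]1(C)C(=C)[Si](C)(C)C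
F5 | step 7 | (1R,2R,3S)-2-(dimethoxymethyl)-3-methyl-1-(propan-2-yl)-3-[1-(trimethylsilyl)ethenyl]cyclopentan-1-ol | COC(OC)[C@H]1[C@](O)(C(C)C)CC[C@]1(C)C(=C)[Si](C)(C)C
F6 | step 7 | (1R,2R,3S)-2-(dimethoxymethyl)-3-(1-iodoethenyl)-3-methyl-1-(propan-2-yl)cyclopentan-1-ol | COC(OC)[C@H]1[C@](O)(C(C)C)CC[C@]1(C)C(I)=C
F7 | step 13 | 3,4-O-phenylboronate of (3R,3aS,4S,8S,8aS)-8a-methyl-6-methylidene-3-(propan-2-yl)decahydroazulene-3,4,8-triol | c1ccccc1B2O[C@H]3CC(=C)C[C@H](O)[C@@]4(C)CC[C@@](O2)(C(C)C)[C@H]34
F8 | step 13 | 3,4-O-phenylboronate of (3R,3aS,4S,8aS)-3,4-dihydroxy-8a-methyl-6-methylidene-3-(propan-2-yl)octahydroazulen-8(1H)-one | c1ccccc1B2O[C@H]3CC(=C)CC(=O)[C@@]4(C)CC[C@@](O2)(C(C)C)[C@H]34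
F9 | step 13 | (3R,3aS,4S,8aS)-3,4-dihydroxy-8a-methyl-6-methylidene-3-(propan-2-yl)octahydroazulen-8(1H)-one | O[C@H]1CC(=C)CC(=O)[C@@]2(C)CC[C@@](O)(C(C)C)[C@H]12
A1 | alternative 1 | 3-(1-methyl-2,7-dioxocycloheptyl)propanal | O=CCCC1(C)C(=O)CCCCC1=O
A2 | alternative 1 | (3aR,8aS)-3a-hydroxy-8a-methyloctahydroazulene-3,8-dione (cis-fused) | C1CCCC(=O)[C@@]2(C)CCC(=O)[C@@]12O
A3 | alternative 2 | (2-methyl-1,3-dioxolan-2-yl)acetaldehyde | CC1(CC=O)OCCO1
A4 | alternative 2 | (2S,3S)-2-[(1S)-1-hydroxy-2-(2-methyl-1,3-dioxolan-2-yl)ethyl]-3-methyl-3-[1-(trimethylsilyl)ethenyl]cyclopentan-1-one | O[C@@H](CC1(C)OCCO1)[C@@H]2[C@@](C)(C(=C)[Si](C)(C)C)CCC2=O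
A5 | alternative 3 | (2Z,5S,6R,7R)-5-{[tert-butyl(dimethyl)silyl]oxy}-6,7-epoxy-3,10-dimethyl-7-(propan-2-yl)cyclodec-2-en-1-one (either C10 epimer) | CC1CC[C@]2(C(C)C)O[C@@H]2[C@@H](O[Si](C)(C)C(C)(C)C)C/C(C)=C\C1=O
A6 | alternative 3 | (3R,3aS,4S,8aS)-4-{[tert-butyl(dimethyl)silyl]oxy}-3-hydroxy-6,8a-dimethyl-3-(propan-2-yl)-2,3,3a,4,5,8a-hexahydroazulen-8(1H)-one | CC(C)(C)[Si](C)(C)O[C@H]1CC(C)=CC(=O)[C@@]2(C)CC[C@@](O)(C(C)C)[C@H]12
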